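## Retrosynthetic overview

1. The acrylic acid is disconnected last, at the C=C bond: Knoevenagel–Doebner condensation of a C5 aldehyde with malonic acid.
2. The C2–aryl bond comes from a visible-light/Ni arylation of the C2–H bond. A radical relayed from a silyl tether on the C3 CH2O group opens that position, and the aryl group enters trans to C3.
3. The C3–C3a bond comes from an intramolecular aryllithium 5-exo opening of an aryl glycidyl ether (SN2, inversion). The C3 stereocentre is purchased as (S)-glycidyl nosylate.
4. The O–CH2 bond comes from alkylation of 5-bromovanillin.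
5. Only one ring is formed, the dihydrofuran, in step 2; both benzene rings are purchased.

Assumption: 4-bromo-2-methoxyphenyl acetate (7) is treated as a catalogue item (it is the acetate of commodity 4-bromoguaiacol); if it has to be made, add one acetylation step.

## Route

**Step 1**
Reactants: 1, 5-bromovanillin (3-bromo-4-hydroxy-5-methoxybenzaldehyde); 2, (S)-glycidyl nosylate ([(2S)-oxiran-2-yl]methyl 3-nitrobenzenesulfonate)
Product: 3, 3-bromo-5-methoxy-4-{[(2S)-oxiran-2-yl]methoxy}benzaldehyde
Conditions: K2CO3 (1.5 equiv), DMF, 50 °C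
Reagents that add atoms: (S)-glycidyl nosylate, O=S(=O)(OC[C@@H]1CO1)c1cccc([N+](=O)[O-])c1
Why: Williamson O-alkylation at the primary sulfonate carbon; no bond to the stereocentre is broken, so the purchased (S)-oxirane is carried over unchanged.

**Step 2**
Reactants: 3, 3-bromo-5-methoxy-4-{[(2S)-oxiran-2-yl]methoxy}benzaldehyde
Product: 4, (3R)-3-(hydroxymethyl)-7-methoxy-2,3-dihydro-1-benzofuran-5-carbaldehyde
Conditions: LiN(Me)CH2CH2NMe2 (1.1 equiv), THF, −78 °C; then t-BuLi (2.1 equiv), −78 → 0 °C; aq. NH4Cl, brief 1 M HCl
Reagents that add atoms: none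
Why: The aldehyde is masked in situ as its lithium α-amino alkoxide (Comins protection), and Br/Li exchange followed by Parham-type 5-exo aryllithium opening of the oxirane at its stereogenic carbon (SN2, inversion) converts the purchased (S) C–O centre into the (R) C3–aryl centre.

**Step 3**
Reactants: 4, (3R)-3-(hydroxymethyl)-7-methoxy-2,3-dihydro-1-benzofuran-5-carbaldehyde; 5, (bromomethyl)chlorodimethylsilane
Product: 6, (3S)-3-({[(bromomethyl)dimethylsilyl]oxy}methyl)-7-methoxy-2,3-dihydro-1-benzofuran-5-carbaldehyde (same geometry at C3 as 4; only the CIP descriptor changes)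
Conditions: 5 (1.2 equiv), imidazole (1.5 equiv), CH2Cl2, 0 °C; non-aqueous work-up, used directly
Reagents that add atoms: (bromomethyl)chlorodimethylsilane, C[Si](C)(Cl)CBr
Why: Routine silylation of the primary alcohol installs the radical-relay tether without touching C3.

**Step 4**
Reactants: 6, (3S)-3-({[(bromomethyl)dimethylsilyl]oxy}methyl)-7-methoxy-2,3-dihydro-1-benzofuran-5-carbaldehyde; 7, 4-bromo-2-methoxyphenyl acetate
Product: 9, (2S,3R)-2-(4-hydroxy-3-methoxyphenyl)-3-(hydroxymethyl)-7-methoxy-2,3-dihydro-1-benzofuran-5-carbaldehyde, via 8, the (2S,3R) C2-arylated trimethylsilyl ether / aryl acetate (not isolated)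
Conditions: 7 (2 equiv), NiBr2·glyme (2 mol%), dtbbpy (2.4 mol%), Ir[dF(CF3)ppy]2(dtbbpy)PF6 (1 mol%), (TMS)3SiH (1.3 equiv, syringe pump), Na2CO3 (2 equiv), DME (0.02 M), 450 nm LEDs, 25 °C; then K2CO3, MeOH, rt, same pot
Reagents that add atoms: 4-bromo-2-methoxyphenyl acetate, COc1cc(Br)ccc1OC(C)=O (the acetyl group is lost in the methanolysis)
Why: Proposed new method: the photogenerated (TMS)3Si• abstracts Br from the tether to give a Me2Si–CH2• radical, which takes the γ C2–H by 1,6-HAT through a seven-membered transition state (the long Si–C and Si–O bonds disfavour the six-membered 1,5-HAT at C3–H), the tether becoming an OSiMe3 group; the resulting α-aryloxy C2 radical is captured by (dtbbpy)Ni(Ar)Br formed from 7, and reductive elimination from Ni(III) forms the C2–aryl bond anti to the C3 CH2OSiMe3 group, giving the 2,3-trans (2S) product under control of C3, after which methanolysis removes the Me3Si ether and the acetate. The closest known reactions are silyl-radical-mediated Ni/photoredox cross-electrophile coupling of alkyl bromides with aryl bromides and γ-selective 1,6-HAT of halomethylsilyl ethers in photoinduced Pd-catalysed alcohol desaturation; coupling the relayed radical to an aryl–Ni species, and doing so at the C2–H of a dihydrobenzofuran, is new.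

**Step 5**
Reactants: 9, (2S,3R)-2-(4-hydroxy-3-methoxyphenyl)-3-(hydroxymethyl)-7-methoxy-2,3-dihydro-1-benzofuran-5-carbaldehyde; 10, malonic acid
Product: 11, (E)-3-[(2S,3R)-2-(4-hydroxy-3-methoxyphenyl)-3-(hydroxymethyl)-7-methoxy-2,3-dihydro-1-benzofuran-5-yl]prop-2-enoic acid (target)
Conditions: malonic acid (3 equiv), pyridine, piperidine (0.2 equiv), 60 °C; then 1 M HCl
Reagents that add atoms: malonic acid, O=C(O)CC(=O)O (one CO2 is lost)
Why: Knoevenagel–Doebner condensation with decarboxylation gives the (E)-cinnamic acid directly in the presence of the free phenol and alcohol, and neither C2–H nor C3–H is acidic enough to epimerise.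

## Compound list

1 | 5-bromovanillin (3-bromo-4-hydroxy-5-methoxybenzaldehyde) | COc1cc(C=O)cc(Br)c1O | starting material
2 | (S)-glycidyl nosylate, [(2S)-oxiran-2-yl]methyl 3-nitrobenzenesulfonate | O=S(=O)(OC[C@@H]1CO1)c1cccc([N+](=O)[O-])c1 | starting material
3 | 3-bromo-5-methoxy-4-{[(2S)-oxiran-2-yl]methoxy}benzaldehyde | COc1cc(C=O)cc(Br)c1OC[C@@H]1CO1 | intermediate
4 | (3R)-3-(hydroxymethyl)-7-methoxy-2,3-dihydro-1-benzofuran-5-carbaldehyde | COc1cc(C=O)cc2c1OC[C@H]2CO | intermediate
5 | (bromomethyl)chlorodimethylsilane | C[Si](C)(Cl)CBr | starting material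
6 | (3S)-3-({[(bromomethyl)dimethylsilyl]oxy}methyl)-7-methoxy-2,3-dihydro-1-benzofuran-5-carbaldehyde | COc1cc(C=O)cc2c1OC[C@H]2CO[Si](C)(C)CBr | intermediate
7 | 4-bromo-2-methoxyphenyl acetate | COc1cc(Br)ccc1OC(C)=O | starting material
8 | 4-[(2S,3R)-5-formyl-7-methoxy-3-{[(trimethylsilyl)oxy]methyl}-2,3-dihydro-1-benzofuran-2-yl]-2-methoxyphenyl acetate (not isolated) | COc1cc([C@H]2Oc3c(OC)cc(C=O)cc3[C@@H]2CO[Si](C)(C)C)ccc1OC(C)=O | intermediate
9 | (2S,3R)-2-(4-hydroxy-3-methoxyphenyl)-3-(hydroxymethyl)-7-methoxy-2,3-dihydro-1-benzofuran-5-carbaldehyde | COc1cc([C@H]2Oc3c(OC)cc(C=O)cc3[C@@H]2CO)ccc1O | intermediate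
10 | malonic acid | O=C(O)CC(=O)O | starting material
11 | (E)-3-[(2S,3R)-2-(4-hydroxy-3-methoxyphenyl)-3-(hydroxymethyl)-7-methoxy-2,3-dihydro-1-benzofuran-5-yl]prop-2-enoic acid | COc1cc([C@H]2Oc3c(OC)cc(/C=C/C(=O)O)cc3[C@@H]2CO)ccc1O | target

## Step count and risks

Total steps: 5. Longest linear sequence: 5.

Steps most likely to fail:

1. **Step 4 (proposed new step).** The Si–CH2• radical may couple with Ni or be reduced before the 1,6-HAT, 1,5-HAT at the benzylic C3–H would scramble C3, and β-H elimination would give the benzofuran. Fallback with known chemistry: bring the C2 aryl group in before ring closure. Add the O-protected 4-hydroxy-3-methoxyphenyl Grignard to 2,3-O-isopropylideneglyceraldehyde (either enantiomer is available), etherify the benzylic carbinol with the bromophenol (Mitsunobu for inversion, or SNAr on the aryl fluoride for retention, chosen to give 2S,3R), convert the acetonide to the terminal epoxide, and close the ring with the same Br/Li 5-exo epoxide opening. This needs no C–H arylation.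

2. **Step 2.** The in situ aldehyde masking may be incomplete, or 6-endo opening may compete. Fallback: remove the carbonyl from the cyclisation altogether. Start from 4,6-dibromo-2-methoxyphenol, use ortho-selective Br/Li exchange for the 5-exo closure, then install the C5 aldehyde by a second Br/Li exchange and DMF quench.

3. **Step 5.** The free p-hydroxybenzyl aryl ether may ring-open through a quinone methide in warm amine base. Fallback: replace the condensation with an olefination at room temperature, using Ph3P=CHCO2t-Bu (Wittig) and then TFA to release the acid (one extra step).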